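The route rests on cutting both exocyclic bonds at C1, the only sp3 carbon of the six-membered carbocycle, which bears OMe and a prenyl group between the C2 carbonyl and the C6 enol. These two substituents are the halves of methyl 1,1-dimethylallyl ether. A chiral dirhodium carbene generated at C1 from a para-quinone diazide should capture the oxygen of that ether; [2,3]-shift of the oxonium ylide then forms C1–OMe and C1–CH2 in one dearomatising, face-selective operation. The precursor is the fully substituted 4-diazocyclohexa-2,5-dienone that already carries the 3-phenylpropanoyl group at C3, the prenyl group at C5 and methyl ethers on the C2 and C6 oxygens.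

Key step: step 7

Remarks on the chemistry (assumptions, each stated once)
- Atom labels: the ring carbons of the target are called C1 (sp3, OMe and prenyl), C2 (C=O), C3 (acyl), C4 (C–OH), C5 (prenyl) and C6 (C–OH). The same labels are used for 10, 13 and 14; names in the compound list use systematic locants.
- Structure check: C1 is (S) in the target and in 14. The target SMILES shows one tautomer of an enolised triketone, and hydrolysis of 14 leads into that tautomeric set. The structures of the quinone diazide and of its rearrangement product were re-derived and need no correction.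
- Sense of induction: Rh2(PTTL)4 is defined as the enantiomer that delivers (S) at C1.
- Precursor design: methyl is kept on both flanking oxygens. It offers no O–H, no hydrogen that can shift to the carbene, no second Lewis-basic atom for a cyclic ylide and no alkene, and it survives every step before the carbene step. The weak point is that both neighbours of C1 are C–OMe, so the catalyst must tell the acyl-bearing half of the ring from the prenyl-bearing half.
- Reagents: tert-butyl 2-methylbut-3-en-2-yl carbonate (4) and 4-diazoniobenzenesulfonate are taken as purchased.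

Step 1
Reactants: 1 3,5-dimethoxyphenol; 2 3-phenylpropanoic acid
Product: 3 1-(2-hydroxy-4,6-dimethoxyphenyl)-3-phenylpropan-1-one
Conditions: BF3·OEt2 (neat), 85 °C; then H2O
Reagents that add atoms: none
Why: Friedel–Crafts acylation run as a BF3-mediated Fries-type process, in which the electron-rich phenol is acylated next to its hydroxyl because the ortho-hydroxy ketone is held as a difluoroboron chelate that the aqueous work-up hydrolyses.

Step 2
Reactants: 3 1-(2-hydroxy-4,6-dimethoxyphenyl)-3-phenylpropan-1-one; 4 tert-butyl 2-methylbut-3-en-2-yl carbonate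
Product: 5 1-[2,4-dimethoxy-6-(2-methylbut-3-en-2-yloxy)phenyl]-3-phenylpropan-1-one
Conditions: Pd(PPh3)4 (3 mol%, zerovalent palladium), THF, 0 °C → rt
Reagents that add atoms: none
Why: Tsuji–Trost allylic etherification, in which ionisation and decarboxylation of 4 give a 1,1-dimethyl-π-allylpalladium complex and tert-butoxide, and the derived phenoxide attacks the more substituted allyl terminus under kinetic control to give the tertiary aryl ether.

Step 3
Reactants: 5 1-[2,4-dimethoxy-6-(2-methylbut-3-en-2-yloxy)phenyl]-3-phenylpropan-1-one
Product: 7 1-[2-hydroxy-4,6-dimethoxy-3-(3-methylbut-2-en-1-yl)phenyl]-3-phenylpropan-1-one, via ortho-dienone 6 (not isolated)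
Conditions: PhMe, 110 °C
Reagents that add atoms: none
Why: Aromatic Claisen rearrangement, in which the [3,3]-shift delivers the allyl terminus to the only free ortho carbon, turns the 1,1-dimethylallyl unit into a linear prenyl group, and dienone 6 tautomerises to the hydrogen-bonded phenol.

Step 4
Reactants: 7 1-[2-hydroxy-4,6-dimethoxy-3-(3-methylbut-2-en-1-yl)phenyl]-3-phenylpropan-1-one
Product: 9 1-[3-amino-6-hydroxy-2,4-dimethoxy-5-(3-methylbut-2-en-1-yl)phenyl]-3-phenylpropan-1-one, via azo dye 8 (not isolated)
Conditions: 4-diazoniobenzenesulfonate (1.1 equiv), NaOH, THF/H2O, 0 °C; then Na2S2O4, 50 °C, under argon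
Reagents that add atoms: 4-diazoniobenzenesulfonate, [O-]S(=O)(=O)c1ccc(cc1)[N+]#N
Why: Azo coupling (electrophilic aromatic substitution) of the phenoxide can occur only at the one unsubstituted ring carbon, para to the oxygen and activated by both methoxy groups, and dithionite reduction then cleaves the N=N bond to the aminophenol under basic conditions that leave ketone, prenyl group and ethers alone.

Step 5
Reactants: 9 1-[3-amino-6-hydroxy-2,4-dimethoxy-5-(3-methylbut-2-en-1-yl)phenyl]-3-phenylpropan-1-one
Product: 10 4-diazo-3,5-dimethoxy-2-(3-methylbut-2-en-1-yl)-6-(3-phenylpropanoyl)cyclohexa-2,5-dien-1-one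
Conditions: tBuONO (1.1 equiv), AcOH, THF, 0 °C, dark; NaHCO3 wash
Reagents that add atoms: tert-butyl nitrite, CC(C)(C)ON=O
Why: Diazotisation with an alkyl nitrite under weakly acidic, halide-free conditions gives the diazonium ion, whose para-hydroxyl is acidic enough to lose its proton at once, so the neutral para-quinone diazide is obtained while the prenyl double bond is spared.

Step 6
Reactants: 11 2-methylbut-3-en-2-ol
Product: 12 3-methoxy-3-methylbut-1-ene
Conditions: NaH, MeI, diglyme, 0 °C → rt; distil from the reaction mixture
Reagents that add atoms: iodomethane, CI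
Why: Williamson ether synthesis, in which the sodium alkoxide of the tertiary allylic alcohol displaces iodide from iodomethane (SN2 at methyl), so no substitution at the hindered carbinol carbon is needed.

Step 7
Reactants: 10 4-diazo-3,5-dimethoxy-2-(3-methylbut-2-en-1-yl)-6-(3-phenylpropanoyl)cyclohexa-2,5-dien-1-one; 12 3-methoxy-3-methylbut-1-ene
Product: 14 (4S)-3,4,5-trimethoxy-2,4-bis(3-methylbut-2-en-1-yl)-6-(3-phenylpropanoyl)cyclohexa-2,5-dien-1-one, via oxonium ylide 13 (not isolated)
Conditions: Rh2(PTTL)4 (2 mol%, enantiomer chosen for the configuration of 14; dirhodium tetrakis[N-phthaloyl-tert-leucinate], both rhodium atoms divalent), 12 (20 equiv), CH2Cl2, 0 °C → rt, slow addition of 10, dark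
Reagents that add atoms: none
Why: Proposed new method: loss of dinitrogen at the dirhodium catalyst gives an electrophilic rhodium-bound 4-oxocyclohexadienylidene at C1, the ether oxygen of 12 adds to it, and the oxonium ylide 13, whose negative charge is spread as a phenoxide, passes through a five-membered transition state in which the vinyl CH2 bonds to C1 while the O–CMe2 bond breaks, so OMe stays on C1 and the allyl unit arrives as a linear prenyl group with loss of aromaticity. The closest known reaction type is dirhodium-catalysed oxonium ylide formation from diazo carbonyl compounds and allyl ethers followed by [2,3]-sigmatropic rearrangement, together with dirhodium carbene transfer from quinone diazides. No ring is closed. The C1 stereocentre is set by catalyst control: the shift must take place while the ylide is still held in the chiral phthalimido-carboxylate pocket, which has to tell the acyl-flanked half of the ring from the prenyl-flanked half and so select one face of C1. The step needs oxygen capture to beat cyclopropanation of the vinyl or prenyl double bonds and ionisation of the tertiary allyl oxonium; the large excess of 12 (whose vinyl group sits on a quaternary carbon and is hindered), slow addition of 10 and low temperature favour the ylide, the flanking methyl ethers offer no O–H and no hydrogen that can migrate, and the position of the diazo group fixes the site at C1.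

Step 8
Reactants: 14 (4S)-3,4,5-trimethoxy-2,4-bis(3-methylbut-2-en-1-yl)-6-(3-phenylpropanoyl)cyclohexa-2,5-dien-1-one
Product: 15 (6S)-3,5-dihydroxy-6-methoxy-4,6-bis(3-methylbut-2-en-1-yl)-2-(3-phenylpropanoyl)cyclohexa-2,4-dien-1-one (CNP0319461.1)
Conditions: 1 M aq. HCl, THF, rt → 40 °C
Reagents that add atoms: water, O
Why: Acid-catalysed hydrolysis of the two β-methoxy enone (vinylogous ester) units by addition of water and loss of methanol gives the enolised triketone drawn for the target, while the C1 methyl ether, an ordinary tertiary alkyl ether that cannot ionise next to a carbonyl, stays and the quaternary stereocentre is untouched.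

Compound list
1 | 3,5-dimethoxyphenol | COc1cc(O)cc(OC)c1 | starting material
2 | 3-phenylpropanoic acid | OC(=O)CCc1ccccc1 | starting material
3 | 1-(2-hydroxy-4,6-dimethoxyphenyl)-3-phenylpropan-1-one | COc1cc(O)c(C(=O)CCc2ccccc2)c(OC)c1 | intermediate
4 | tert-butyl 2-methylbut-3-en-2-yl carbonate | CC(C)(C)OC(=O)OC(C)(C)C=C | starting material
5 | 1-[2,4-dimethoxy-6-(2-methylbut-3-en-2-yloxy)phenyl]-3-phenylpropan-1-one | COc1cc(OC)c(C(=O)CCc2ccccc2)c(OC(C)(C)C=C)c1 | intermediate
6 | 3,5-dimethoxy-6-(3-methylbut-2-en-1-yl)-2-(3-phenylpropanoyl)cyclohexa-2,4-dien-1-one (ortho-dienone, racemic, transient) | O=C1C(CC=C(C)C)C(OC)=CC(OC)=C1C(=O)CCc1ccccc1 | intermediate (not isolated)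
7 | 1-[2-hydroxy-4,6-dimethoxy-3-(3-methylbut-2-en-1-yl)phenyl]-3-phenylpropan-1-one | COc1cc(OC)c(C(=O)CCc2ccccc2)c(O)c1CC=C(C)C | intermediate
8 | 4-{(E)-[4-hydroxy-2,6-dimethoxy-3-(3-methylbut-2-en-1-yl)-5-(3-phenylpropanoyl)phenyl]diazenyl}benzenesulfonic acid (azo dye, present as its sodium salt) | COc1c(/N=N/c2ccc(cc2)S(=O)(=O)O)c(OC)c(C(=O)CCc2ccccc2)c(O)c1CC=C(C)C | intermediate (not isolated)
9 | 1-[3-amino-6-hydroxy-2,4-dimethoxy-5-(3-methylbut-2-en-1-yl)phenyl]-3-phenylpropan-1-one | COc1c(N)c(OC)c(C(=O)CCc2ccccc2)c(O)c1CC=C(C)C | intermediate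
10 | 4-diazo-3,5-dimethoxy-2-(3-methylbut-2-en-1-yl)-6-(3-phenylpropanoyl)cyclohexa-2,5-dien-1-one (para-quinone diazide) | [N-]=[N+]=C1C(OC)=C(C(=O)CCc2ccccc2)C(=O)C(CC=C(C)C)=C1OC | intermediate
11 | 2-methylbut-3-en-2-ol | CC(C)(O)C=C | starting material
12 | 3-methoxy-3-methylbut-1-ene | COC(C)(C)C=C | intermediate
13 | 3,5-dimethoxy-4-[methyl(2-methylbut-3-en-2-yl)oxonio]-2-(3-methylbut-2-en-1-yl)-6-(3-phenylpropanoyl)phenolate (oxonium ylide, rhodium-associated) | C[O+](C(C)(C)C=C)c1c(OC)c(C(=O)CCc2ccccc2)c([O-])c(CC=C(C)C)c1OC | intermediate (not isolated)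
14 | (4S)-3,4,5-trimethoxy-2,4-bis(3-methylbut-2-en-1-yl)-6-(3-phenylpropanoyl)cyclohexa-2,5-dien-1-one | CO[C@]1(CC=C(C)C)C(OC)=C(C(=O)CCc2ccccc2)C(=O)C(CC=C(C)C)=C1OC | intermediate
15 | (6S)-3,5-dihydroxy-6-methoxy-4,6-bis(3-methylbut-2-en-1-yl)-2-(3-phenylpropanoyl)cyclohexa-2,4-dien-1-one | CO[C@]1(CC=C(C)C)C(=O)C(C(=O)CCc2ccccc2)=C(O)C(CC=C(C)C)=C1O | target

Total step count: 8 (steps 1–5, 7 and 8 on the main line; step 6 supplies the ether).
Longest linear sequence: 7 steps (1 → 2 → 3 → 4 → 5 → 7 → 8).

Steps most likely to fail

Step 7. The carbene may add to a double bond (the vinyl group of 12 or a prenyl group) faster than the hindered ether oxygen captures it. The oxonium ylide may ionise at the tertiary allyl–oxygen bond and recombine without selectivity. The ylide may also leave rhodium before the shift, which erases face selectivity. The fallback uses known chemistry and sets out from 7. O-Alkylation with prenyl bromide (K2CO3, DMF, 50 °C) should give 1-{4,6-dimethoxy-3-(3-methylbut-2-en-1-yl)-2-[(3-methylbut-2-en-1-yl)oxy]phenyl}-3-phenylpropan-1-one F1. Heating (N,N-diethylaniline, 190 °C) should move the O-prenyl group by successive Claisen and Cope shifts to the only open ring carbon, para to the oxygen, and give 1-[2-hydroxy-4,6-dimethoxy-3,5-bis(3-methylbut-2-en-1-yl)phenyl]-3-phenylpropan-1-one F2. Oxidative dearomatisation with PhI(OAc)2 in methanol at 0 °C should add methanol at the para carbon and give racemic 3,4,5-trimethoxy-2,4-bis(3-methylbut-2-en-1-yl)-6-(3-phenylpropanoyl)cyclohexa-2,5-dien-1-one F3. Preparative chromatography on a chiral stationary phase then separates the (4S)-enantiomer, which is 14, from (4R)-3,4,5-trimethoxy-2,4-bis(3-methylbut-2-en-1-yl)-6-(3-phenylpropanoyl)cyclohexa-2,5-dien-1-one F4, and the route is rejoined at 14.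

Step 2. O-Alkylation of the hydrogen-bonded, hindered phenol may be slow, and palladium may isomerise the tertiary ether to the linear prenyl ether or divert the allyl unit to carbon, so that step 3 no longer delivers the ortho-prenyl phenol cleanly. The fallback sets out from 3 and replaces steps 2 and 3 by halogenation and cross-coupling. Iodination with N-iodosuccinimide (catalytic CF3CO2H, MeCN, 0 °C) should take place ortho to the free hydroxyl and give 1-(2-hydroxy-3-iodo-4,6-dimethoxyphenyl)-3-phenylpropan-1-one F5, with any regioisomer removed by chromatography. Stille coupling of the iodide with tributyl(3-methylbut-2-en-1-yl)stannane (Pd(PPh3)4, zerovalent palladium, DMF, 90 °C) should attach the prenyl group through its CH2 terminus and return to the route at 7.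

Step 8. Prolonged exposure to acid may drive cyclisation of a freed enol oxygen onto a prenyl double bond, or hydrolysis of the hindered enol ether at C6 may stall after the first methyl group is lost. The fallback sets out from 14 and cleaves the O–CH3 bonds by nucleophilic attack at methyl, without acid, in two stages. LiCl in DMF at 70 °C should remove the methyl group of the acyl-flanked vinylogous ester and give (4R)-3-hydroxy-4,5-dimethoxy-4,6-bis(3-methylbut-2-en-1-yl)-2-(3-phenylpropanoyl)cyclohexa-2,5-dien-1-one F6. Its spatial arrangement at the quaternary carbon is that of 14; the descriptor changes only because the ranking of the two ring branches switches. Lithium propane-1-thiolate in DMPU (rt → 50 °C, under argon) should then demethylate the remaining enol ether of the now anionic substrate, which can no longer undergo conjugate addition. Brief cold acidification to pH 4 returns to the route at 15.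

Further compounds
F1 | step 7 | 1-{4,6-dimethoxy-3-(3-methylbut-2-en-1-yl)-2-[(3-methylbut-2-en-1-yl)oxy]phenyl}-3-phenylpropan-1-one | COc1cc(OC)c(C(=O)CCc2ccccc2)c(OCC=C(C)C)c1CC=C(C)C
F2 | step 7 | 1-[2-hydroxy-4,6-dimethoxy-3,5-bis(3-methylbut-2-en-1-yl)phenyl]-3-phenylpropan-1-one | COc1c(CC=C(C)C)c(OC)c(C(=O)CCc2ccccc2)c(O)c1CC=C(C)C
F3 | step 7 | racemic 3,4,5-trimethoxy-2,4-bis(3-methylbut-2-en-1-yl)-6-(3-phenylpropanoyl)cyclohexa-2,5-dien-1-one | COC1(CC=C(C)C)C(OC)=C(C(=O)CCc2ccccc2)C(=O)C(CC=C(C)C)=C1OC
F4 | step 7 | (4R)-3,4,5-trimethoxy-2,4-bis(3-methylbut-2-en-1-yl)-6-(3-phenylpropanoyl)cyclohexa-2,5-dien-1-one | CO[C@@]1(CC=C(C)C)C(OC)=C(C(=O)CCc2ccccc2)C(=O)C(CC=C(C)C)=C1OC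
F5 | step 2 | 1-(2-hydroxy-3-iodo-4,6-dimethoxyphenyl)-3-phenylpropan-1-one | COc1cc(OC)c(C(=O)CCc2ccccc2)c(O)c1I
F6 | step 8 | (4R)-3-hydroxy-4,5-dimethoxy-4,6-bis(3-methylbut-2-en-1-yl)-2-(3-phenylpropanoyl)cyclohexa-2,5-dien-1-one | CO[C@]1(CC=C(C)C)C(O)=C(C(=O)CCc2ccccc2)C(=O)C(CC=C(C)C)=C1OC
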